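## Retrosynthetic overview

1. The O1–C2 bond is made last. The dihydrofuran ring, the only ring the route builds, closes when a fully silylated, acyclic benzylic 2-pyridyl sulfone (C3 fixed, C2 a mixture of both epimers) meets fluoride: desilylation, 1,6-elimination of sulfinate to a p-quinone methide, then oxa-Michael closure.
2. Enabling feature: O4' of the 3,4-dihydroxyphenyl ring is para to C2, so C2 can become the exocyclic carbon of a p-quinone methide. The phenol oxygen O1 of the stilbene-bearing benzene ring is ortho to C3a, so it reaches C2 through a five-membered (5-exo-trig) transition state in which C3 dictates the 2,3-trans outcome.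
3. C2–aryl bond: Pd-catalysed α-arylation of a β,β-diarylethyl sulfone with silylated 4-bromocatechol. The sulfonyl group is a temporary linchpin (acceptor activation, carbanion stabilisation, leaving group) that the last step removes.
4. C3–aryl bond and the only stereocenter that must be controlled: Rh/Chiraphos conjugate addition of a 3,5-bis(silyloxy)phenylboronic acid to an (E)-vinyl 2-pyridyl sulfone.
5. The vinyl sulfone comes from HWE olefination of a stilbene aldehyde, itself made by Heck coupling of silylated 5-bromosalicylaldehyde with 3,5-bis(silyloxy)styrene.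

Key step: step 11

Abbreviations: TBS = tert-butyldimethylsilyl; TBSO = tert-butyldimethylsilyloxy.

Remark (assumption): in step 8, (R,R)-Chiraphos is taken to give the (S) configuration at the new diarylmethine carbon; if the sense of induction on this substrate is the opposite, (S,S)-Chiraphos is used and nothing else changes.

## Route

Step 1
Reactants: 1 3,5-dihydroxybenzaldehyde
Product: 2 3,5-bis(TBSO)benzaldehyde
Conditions: TBSCl (2.4 equiv), imidazole, DMF, rt
Reagents that add atoms: tert-butyldimethylsilyl chloride, CC(C)(C)[Si](C)(C)Cl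
Why: Imidazole-promoted silyl ether formation masks both phenols for the organometallic steps that follow.

Step 2
Reactants: 2 3,5-bis(TBSO)benzaldehyde
Product: 3 3,5-bis(TBSO)styrene
Conditions: Ph3PCH3Br, KHMDS, THF, 0 °C to rt
Reagents that add atoms: methyltriphenylphosphonium bromide, C[P+](c1ccccc1)(c1ccccc1)c1ccccc1.[Br-]
Why: Wittig methylenation of the aldehyde gives the terminal styrene needed as the Heck partner.

Step 3
Reactants: 4 5-bromo-2-hydroxybenzaldehyde
Product: 5 5-bromo-2-(TBSO)benzaldehyde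
Conditions: TBSCl (1.2 equiv), imidazole, DMF, rt
Reagents that add atoms: tert-butyldimethylsilyl chloride, CC(C)(C)[Si](C)(C)Cl
Why: Silyl ether formation protects the phenol that later becomes O1, so it cannot interfere with the palladium, lithium and rhodium chemistry.

Step 4
Reactants: 5 5-bromo-2-(TBSO)benzaldehyde; 3 3,5-bis(TBSO)styrene
Product: 6 5-[(E)-2-(3,5-bis(TBSO)phenyl)ethenyl]-2-(TBSO)benzaldehyde
Conditions: Pd2(dba)3 (2 mol%), [HP(t-Bu)3]BF4, Cy2NMe, dioxane, 60 °C
Reagents that add atoms: none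
Why: Mizoroki–Heck coupling of the aryl bromide with the terminal styrene should give the (E)-stilbene by syn-carbopalladation and syn β-hydride elimination, under conditions mild enough for the aldehyde and the aryl silyl ethers.

Step 5
Reactants: 6 5-[(E)-2-(3,5-bis(TBSO)phenyl)ethenyl]-2-(TBSO)benzaldehyde; 7 2-(methylsulfonyl)pyridine
Product: 9 2-{[(E)-2-{5-[(E)-2-(3,5-bis(TBSO)phenyl)ethenyl]-2-(TBSO)phenyl}ethenyl]sulfonyl}pyridine, via lithiated sulfonylmethylphosphonate 8 (not isolated)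
Conditions: 7, n-BuLi (2.1 equiv), ClP(O)(OEt)2, THF, −78 °C; then 6, −78 °C to rt
Reagents that add atoms: none
Why: Horner–Wadsworth–Emmons olefination, in which the sulfonyl- and phosphoryl-stabilised carbanion made from 7 adds to the aldehyde and loses phosphate to give the (E)-vinyl sulfone; the carbon from 7 is the future C2.

Step 6
Reactants: 10 5-bromobenzene-1,3-diol
Product: 11 1-bromo-3,5-bis(TBSO)benzene
Conditions: TBSCl (2.4 equiv), imidazole, DMF, rt
Reagents that add atoms: tert-butyldimethylsilyl chloride, CC(C)(C)[Si](C)(C)Cl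
Why: Silyl ether formation of both phenols gives an aryl bromide that tolerates bromine–lithium exchange.

Step 7
Reactants: 11 1-bromo-3,5-bis(TBSO)benzene
Product: 14 [3,5-bis(TBSO)phenyl]boronic acid, via aryllithium 12 (not isolated), via lithium aryltriisopropoxyborate 13 (not isolated)
Conditions: n-BuLi, THF, −78 °C; B(Oi-Pr)3, −78 °C to rt; aq. NH4Cl
Reagents that add atoms: triisopropyl borate, CC(C)OB(OC(C)C)OC(C)C; water, O
Why: Bromine–lithium exchange, borylation of the aryllithium and mild hydrolysis is the standard route to an arylboronic acid, and the silyloxy groups are meta to lithium so no silyl migration can occur.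

Step 8
Reactants: 9 2-{[(E)-2-{5-[(E)-2-(3,5-bis(TBSO)phenyl)ethenyl]-2-(TBSO)phenyl}ethenyl]sulfonyl}pyridine; 14 [3,5-bis(TBSO)phenyl]boronic acid
Product: 15 2-{[(2S)-2-[3,5-bis(TBSO)phenyl]-2-{5-[(E)-2-(3,5-bis(TBSO)phenyl)ethenyl]-2-(TBSO)phenyl}ethyl]sulfonyl}pyridine
Conditions: [Rh(acac)(C2H4)2] (5 mol%), (R,R)-Chiraphos (5.5 mol%), 14 (4 equiv), dioxane/H2O (10:1), 100 °C
Reagents that add atoms: none
Why: Rhodium-catalysed asymmetric conjugate addition of an arylboronic acid (Hayashi–Miyaura type) to a β-aryl vinyl 2-pyridyl sulfone, in which the pyridyl nitrogen chelates the aryl–rhodium–Chiraphos complex so that it adds to one face of the alkene and sets C3 (S); the new stereocenter is β to the sulfonyl group and not acidic, and the stilbene alkene is not activated and should stay untouched.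

Step 9
Reactants: 16 4-bromobenzene-1,2-diol
Product: 17 4-bromo-1,2-bis(TBSO)benzene
Conditions: TBSCl (2.4 equiv), imidazole, DMF, rt
Reagents that add atoms: tert-butyldimethylsilyl chloride, CC(C)(C)[Si](C)(C)Cl
Why: Silyl ether formation of the catechol gives the aryl bromide for the α-arylation and the silyl trigger at O4' for the last step.

Step 10
Reactants: 15 2-{[(2S)-2-[3,5-bis(TBSO)phenyl]-2-{5-[(E)-2-(3,5-bis(TBSO)phenyl)ethenyl]-2-(TBSO)phenyl}ethyl]sulfonyl}pyridine; 17 4-bromo-1,2-bis(TBSO)benzene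
Product: 19 2-{[(1RS,2S)-1-[3,4-bis(TBSO)phenyl]-2-[3,5-bis(TBSO)phenyl]-2-{5-[(E)-2-(3,5-bis(TBSO)phenyl)ethenyl]-2-(TBSO)phenyl}ethyl]sulfonyl}pyridine, via zincated sulfone 18 (not isolated)
Conditions: TMPZnCl·LiCl (1.5 equiv), THF, rt; then 17, XPhos Pd G3 (5 mol%), 65 °C
Reagents that add atoms: none
Why: Palladium-catalysed α-arylation of a sulfone through its zincated carbanion (Negishi-type coupling) forms the C2–aryl bond; C2 is left as a mixture of epimers on purpose because step 11 erases it, and C3, β to the sulfonyl group, is not touched.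

Step 11
Reactants: 19 2-{[(1RS,2S)-1-[3,4-bis(TBSO)phenyl]-2-[3,5-bis(TBSO)phenyl]-2-{5-[(E)-2-(3,5-bis(TBSO)phenyl)ethenyl]-2-(TBSO)phenyl}ethyl]sulfonyl}pyridine
Product: 22 4-[(2S,3S)-3-(3,5-dihydroxyphenyl)-5-[(E)-2-(3,5-dihydroxyphenyl)ethenyl]-2,3-dihydro-1-benzofuran-2-yl]benzene-1,2-diol, via heptaphenol sulfone 20 (not isolated), via quinone methide 21 (not isolated)
Conditions: TBAF (10 equiv), degassed THF, 0 °C to rt; aq. NH4Cl/ascorbic acid quench
Reagents that add atoms: none
Why: Fluoride cleaves all seven aryl silyl ethers; the phenoxide at O4' (para to C2) then expels pyridine-2-sulfinate by 1,6-elimination to give p-quinone methide 21, and the phenoxide O1, held ortho to the C3-bearing carbon, adds to the exocyclic carbon C2 with rearomatisation of the catechol ring. The closest known reaction type is the fluoride- or base-triggered generation of quinone methides from silyl-protected hydroxybenzyl sulfones or halides and their intramolecular capture by a phenol, as in the closure of phenylcoumaran (8–5') neolignans. The dihydrofuran ring closes 5-exo-trig, since the C2=C1' double bond of 21 lies outside the new ring. C2 is created from a planar carbon, so both C2 epimers of 19 converge; the C3 stereocenter from step 8 directs O1 to the face of C2 that places the catechol ring anti to the 3,5-dihydroxyphenyl group, and because the oxa-Michael addition is reversible through 21 under these conditions the more stable 2,3-trans isomer (2S,3S) should accumulate. The step needs O- over C-alkylation and ring closure faster than loss of the C3 proton from 21 (which would erase C3); both are secured by the intramolecular, five-membered delivery of O1.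

## Compound list

1 | 3,5-dihydroxybenzaldehyde | O=Cc1cc(O)cc(O)c1 | starting material
2 | 3,5-bis(TBSO)benzaldehyde | O=Cc1cc(O[Si](C)(C)C(C)(C)C)cc(O[Si](C)(C)C(C)(C)C)c1 | intermediate
3 | 3,5-bis(TBSO)styrene | C=Cc1cc(O[Si](C)(C)C(C)(C)C)cc(O[Si](C)(C)C(C)(C)C)c1 | intermediate
4 | 5-bromo-2-hydroxybenzaldehyde | O=Cc1cc(Br)ccc1O | starting material
5 | 5-bromo-2-(TBSO)benzaldehyde | O=Cc1cc(Br)ccc1O[Si](C)(C)C(C)(C)C | intermediate
6 | 5-[(E)-2-(3,5-bis(TBSO)phenyl)ethenyl]-2-(TBSO)benzaldehyde | CC(C)(C)[Si](C)(C)Oc1cc(O[Si](C)(C)C(C)(C)C)cc(/C=C/c2ccc(O[Si](C)(C)C(C)(C)C)c(C=O)c2)c1 | intermediate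
7 | 2-(methylsulfonyl)pyridine | CS(=O)(=O)c1ccccn1 | starting material
8 | lithium (diethoxyphosphoryl)(pyridin-2-ylsulfonyl)methanide (not isolated) | [Li+].CCOP(=O)(OCC)[CH-]S(=O)(=O)c1ccccn1 | intermediate
9 | 2-{[(E)-2-{5-[(E)-2-(3,5-bis(TBSO)phenyl)ethenyl]-2-(TBSO)phenyl}ethenyl]sulfonyl}pyridine | CC(C)(C)[Si](C)(C)Oc1cc(O[Si](C)(C)C(C)(C)C)cc(/C=C/c2ccc(O[Si](C)(C)C(C)(C)C)c(/C=C/S(=O)(=O)c3ccccn3)c2)c1 | intermediate
10 | 5-bromobenzene-1,3-diol | Oc1cc(O)cc(Br)c1 | starting material
11 | 1-bromo-3,5-bis(TBSO)benzene | Brc1cc(O[Si](C)(C)C(C)(C)C)cc(O[Si](C)(C)C(C)(C)C)c1 | intermediate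
12 | [3,5-bis(TBSO)phenyl]lithium (not isolated) | [Li]c1cc(O[Si](C)(C)C(C)(C)C)cc(O[Si](C)(C)C(C)(C)C)c1 | intermediate
13 | lithium [3,5-bis(TBSO)phenyl]tri(propan-2-yloxy)borate (not isolated) | [Li+].CC(C)O[B-](OC(C)C)(OC(C)C)c1cc(O[Si](C)(C)C(C)(C)C)cc(O[Si](C)(C)C(C)(C)C)c1 | intermediate
14 | [3,5-bis(TBSO)phenyl]boronic acid | OB(O)c1cc(O[Si](C)(C)C(C)(C)C)cc(O[Si](C)(C)C(C)(C)C)c1 | intermediate
15 | 2-{[(2S)-2-[3,5-bis(TBSO)phenyl]-2-{5-[(E)-2-(3,5-bis(TBSO)phenyl)ethenyl]-2-(TBSO)phenyl}ethyl]sulfonyl}pyridine | CC(C)(C)[Si](C)(C)Oc1cc(O[Si](C)(C)C(C)(C)C)cc(/C=C/c2ccc(O[Si](C)(C)C(C)(C)C)c(c2)[C@H](c2cc(O[Si](C)(C)C(C)(C)C)cc(O[Si](C)(C)C(C)(C)C)c2)CS(=O)(=O)c2ccccn2)c1 | intermediate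
16 | 4-bromobenzene-1,2-diol | Oc1ccc(Br)cc1O | starting material
17 | 4-bromo-1,2-bis(TBSO)benzene | Brc1ccc(O[Si](C)(C)C(C)(C)C)c(O[Si](C)(C)C(C)(C)C)c1 | intermediate
18 | chloro[(1RS,2S)-2-[3,5-bis(TBSO)phenyl]-2-{5-[(E)-2-(3,5-bis(TBSO)phenyl)ethenyl]-2-(TBSO)phenyl}-1-(pyridin-2-ylsulfonyl)ethyl]zinc (not isolated) | CC(C)(C)[Si](C)(C)Oc1cc(O[Si](C)(C)C(C)(C)C)cc(/C=C/c2ccc(O[Si](C)(C)C(C)(C)C)c(c2)[C@H](c2cc(O[Si](C)(C)C(C)(C)C)cc(O[Si](C)(C)C(C)(C)C)c2)C([Zn]Cl)S(=O)(=O)c2ccccn2)c1 | intermediate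
19 | 2-{[(1RS,2S)-1-[3,4-bis(TBSO)phenyl]-2-[3,5-bis(TBSO)phenyl]-2-{5-[(E)-2-(3,5-bis(TBSO)phenyl)ethenyl]-2-(TBSO)phenyl}ethyl]sulfonyl}pyridine (both C1 epimers) | CC(C)(C)[Si](C)(C)Oc1cc(O[Si](C)(C)C(C)(C)C)cc(/C=C/c2ccc(O[Si](C)(C)C(C)(C)C)c(c2)[C@H](c2cc(O[Si](C)(C)C(C)(C)C)cc(O[Si](C)(C)C(C)(C)C)c2)C(c2ccc(O[Si](C)(C)C(C)(C)C)c(O[Si](C)(C)C(C)(C)C)c2)S(=O)(=O)c2ccccn2)c1 | intermediate
20 | 4-[(1RS,2S)-2-(3,5-dihydroxyphenyl)-2-{5-[(E)-2-(3,5-dihydroxyphenyl)ethenyl]-2-hydroxyphenyl}-1-(pyridin-2-ylsulfonyl)ethyl]benzene-1,2-diol (present as phenoxides, not isolated) | Oc1cc(O)cc(/C=C/c2ccc(O)c(c2)[C@H](c2cc(O)cc(O)c2)C(c2ccc(O)c(O)c2)S(=O)(=O)c2ccccn2)c1 | intermediate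
21 | 4-[(2S)-2-(3,5-dihydroxyphenyl)-2-{5-[(E)-2-(3,5-dihydroxyphenyl)ethenyl]-2-hydroxyphenyl}ethylidene]-2-hydroxycyclohexa-2,5-dien-1-one (p-quinone methide, present as phenoxide, not isolated) | Oc1cc(O)cc(/C=C/c2ccc(O)c(c2)[C@H](c2cc(O)cc(O)c2)C=C2C=CC(=O)C(O)=C2)c1 | intermediate
22 | 4-[(2S,3S)-3-(3,5-dihydroxyphenyl)-5-[(E)-2-(3,5-dihydroxyphenyl)ethenyl]-2,3-dihydro-1-benzofuran-2-yl]benzene-1,2-diol | Oc1cc(O)cc(/C=C/c2ccc3c(c2)[C@H](c2cc(O)cc(O)c2)[C@@H](c2ccc(O)c(O)c2)O3)c1 | target

## Step count and risks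

Total: 11 steps. Longest linear sequence: 7 steps (1 → 2 → 3 → 6 → 9 → 15 → 19 → 22; steps 1, 2, 4, 5, 8, 10, 11).

Steps most likely to fail:

Step 10. The zincated sulfone may fail to transmetalate at its hindered, β-branched carbon, or the α-sulfonylalkyl–palladium intermediate may undergo β-hydride elimination toward C3 instead of reductive elimination. The fallback sets out from 15 and returns to 19 without palladium. Deprotonation of 15 (LDA, THF, −78 °C) and bromination with 1,2-dibromotetrachloroethane should give the α-bromo sulfone F1. In parallel, 17 is converted (n-BuLi, then ZnCl2) into [3,4-bis(TBSO)phenyl]zinc chloride F2. A nickel-catalysed Negishi arylation of the α-bromo sulfone (NiCl2·glyme, bipyridine-type ligand, THF/DMA), which proceeds through an alkyl radical and is known for α-bromo sulfones, then joins the two to give 19 as its C2 epimers, as before.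

Step 8. Carbometalation may be slow at the alkene next to the ortho-silyloxy group, so that protodeboronation of 14 and hydrolytic loss of silyl groups at 100 °C take over, or the facial selectivity may be too low. The fallback sets out from 6 and returns to 15, setting C3 by hydride delivery instead of aryl delivery. Aryllithium 12 (from 11) is added to aldehyde 6 to give the racemic diarylmethanol F3, which is oxidised (Dess–Martin periodinane) to the diaryl ketone F4. Olefination of the ketone with carbanion 8 should give the β,β-diaryl vinyl 2-pyridyl sulfone F5 as separable E and Z isomers. Copper hydride-catalysed asymmetric conjugate reduction (CuCl/NaOt-Bu, BINAP, PhSiH3, toluene), a reaction established for β,β-disubstituted vinyl 2-pyridyl sulfones, then gives 15, each geometric isomer being reduced with the ligand enantiomer that leads to the (S) configuration.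

Step 11. Under basic fluoride the quinone methide 21 may lose the C3 proton (tautomerisation to the triarylethene, which would erase C3), it may alkylate a resorcinol phenoxide of a second molecule at carbon, or a phenoxide may attack the pyridyl sulfone in a Smiles-type substitution; the catecholate is also prone to air oxidation. The fallback sets out from 19 and returns to 22 in two operations without strong base. Desilylation with HF·pyridine (pyridine/THF, 0 °C) gives the free heptaphenol sulfone 20, now isolated. It is then cyclised in degassed pH 7.5 phosphate buffer/MeCN at 37 °C, where only the small equilibrium share of the O4' phenoxide ionises the C–S bond and the quinone methide is captured by the neighbouring neutral phenol before a base can reach C3–H. This fallback makes no compound outside the compound list (F0).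

Further compounds
F1 | step 10 | 2-{[(1RS,2S)-1-bromo-2-[3,5-bis(TBSO)phenyl]-2-{5-[(E)-2-(3,5-bis(TBSO)phenyl)ethenyl]-2-(TBSO)phenyl}ethyl]sulfonyl}pyridine | CC(C)(C)[Si](C)(C)Oc1cc(O[Si](C)(C)C(C)(C)C)cc(/C=C/c2ccc(O[Si](C)(C)C(C)(C)C)c(c2)[C@H](c2cc(O[Si](C)(C)C(C)(C)C)cc(O[Si](C)(C)C(C)(C)C)c2)C(Br)S(=O)(=O)c2ccccn2)c1
F2 | step 10 | [3,4-bis(TBSO)phenyl]zinc chloride | Cl[Zn]c1ccc(O[Si](C)(C)C(C)(C)C)c(O[Si](C)(C)C(C)(C)C)c1
F3 | step 8 | [3,5-bis(TBSO)phenyl]{5-[(E)-2-(3,5-bis(TBSO)phenyl)ethenyl]-2-(TBSO)phenyl}methanol (racemic) | CC(C)(C)[Si](C)(C)Oc1cc(O[Si](C)(C)C(C)(C)C)cc(/C=C/c2ccc(O[Si](C)(C)C(C)(C)C)c(c2)C(O)c2cc(O[Si](C)(C)C(C)(C)C)cc(O[Si](C)(C)C(C)(C)C)c2)c1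
F4 | step 8 | [3,5-bis(TBSO)phenyl]{5-[(E)-2-(3,5-bis(TBSO)phenyl)ethenyl]-2-(TBSO)phenyl}methanone | CC(C)(C)[Si](C)(C)Oc1cc(O[Si](C)(C)C(C)(C)C)cc(/C=C/c2ccc(O[Si](C)(C)C(C)(C)C)c(c2)C(=O)c2cc(O[Si](C)(C)C(C)(C)C)cc(O[Si](C)(C)C(C)(C)C)c2)c1
F5 | step 8 | 2-{[2-[3,5-bis(TBSO)phenyl]-2-{5-[(E)-2-(3,5-bis(TBSO)phenyl)ethenyl]-2-(TBSO)phenyl}ethenyl]sulfonyl}pyridine (E and Z isomers at the new double bond, separated) | CC(C)(C)[Si](C)(C)Oc1cc(O[Si](C)(C)C(C)(C)C)cc(/C=C/c2ccc(O[Si](C)(C)C(C)(C)C)c(c2)C(=CS(=O)(=O)c2ccccn2)c2cc(O[Si](C)(C)C(C)(C)C)cc(O[Si](C)(C)C(C)(C)C)c2)c1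
F0 | step 11 | none | none
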